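## The problem

Target 24 is an achiral 21-membered cyclophane. Ring A (a phenol whose hydroxyl, ether oxygen and alkyl chain are mutually meta) and ring B (a hydroquinone) are joined by one diaryl ether oxygen and by an unbranched chain of fourteen methylene groups. With no stereocentre, the questions are regiochemical and topological: two differently oxygenated arenes must be made, linked at a defined oxygen, and a large ring closed against oligomerisation. Ring B carries the ether oxygen and the chain on the two carbons flanking one hydroxyl, with the second hydroxyl para to it. As a hydroquinone it oxidises easily to the quinone, so it is best carried as its dimethyl ether to the last step. The 1,3,5-pattern of ring A cannot be reached by electrophilic substitution of a phenol, and the classical answer, an Ullmann coupling of two prefabricated rings, would join an electron-rich, ortho-oxygenated position. The enabling feature lies in ring A: the chain-bearing carbon, the neighbouring CH and the ether-bearing carbon are three contiguous atoms at the oxidation level of an ynone whose alkyne terminus carries the ring B oxygen (C(=O)–C≡C–OAr), and the remaining CH–C(OH)–CH unit is acetone activated at both methyl groups. Ring A can therefore be assembled from a C3 electrophile already bonded to the ether oxygen and a C3 bis-nucleophile, but the aryloxy alkyne does not tolerate protic acid, Lewis acids or electrophiles and the aryloxy ynone is a strong Michael acceptor, so both must be made late, under basic conditions, and used at once.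

## Retrosynthesis

**24 ⇒ 23.** The two O–CH3 bonds of ring B are cut first. Methyl ethers are preferred to benzyl or silyl ethers because they survive organolithium reagents, hot hydroxide and 170 °C, and their removal by a boron trihalide leaves the diaryl ether alone. Precursor 23 is an air-stable hydroquinone dimethyl ether. The forward step must only distinguish alkyl aryl from diaryl ethers.

**23 ⇒ 22 ⇒ 21.** Two aryl–carboxyl bonds are reintroduced on ring A, on either side of its hydroxyl. The ester groups are what make the three-carbon nucleophile acidic enough for a one-pot ring synthesis; an unactivated acetone dianion would not serve. Diester 21 looks more complex than 23 but is the direct product of the ring-forming step. The forward reactions must hydrolyse two flanked esters and expel two CO2 units, which is helped by each carboxyl being ortho to the hydroxyl and ortho or para to the aryloxy oxygen.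

**21 ⇒ 17 + 18.** In ring A the bond from the ether-bearing carbon and the bond from the chain-bearing carbon to the two ester-bearing carbons are cut, giving macrocyclic aryloxy ynone 17 and dimethyl acetonedicarboxylate 18. The neighbouring cut, the diaryl ether C–O bond, would need a hindered Ullmann coupling and a separately made 1,3,5-trisubstituted arene. Here the meta pattern follows from the C3 + C3 connectivity, and no aryl–oxygen bond is ever made at ring A. The cut removes a whole ring: 17 has one arene and no stereocentre. The forward reaction must attack the oxygen-bearing alkyne carbon, keep the aryloxy group, and aromatise by aldol condensation.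

**17 ⇒ 14.** The macrocycle is opened at the bond between the alkyne carbon and the ketone carbon, giving terminal ynol ether 14 with an N-methoxy-N-methyl amide at the chain end. The alternative, alkynylation of a chain aldehyde followed by oxidation, was set aside for three reasons:
- zinc or other Lewis acids promote the [2+2] reaction of ynol ethers with carbonyl groups;
- the intermediate aryloxy propargylic carbinol is prone to Meyer–Schuster rearrangement;
- a strong base would enolise the aldehyde.

The amide gives the ynone directly and keeps it masked as a chelated adduct until quench. The forward step needs true high dilution and a base that deprotonates the alkyne without touching the amide.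

**14 ⇒ 12 ⇒ 9 ⇒ 7 + 8.** The amide is traced to acid 12, the ethynyl ether to dichlorovinyl ether 9, and 9 to phenol 7 and trichloroethylene 8 (O–C bond). This is the established route to aryl ynol ethers, and it fixes the order of events. The elimination needs an alkyllithium, which an amide or ester would not survive, so the carboxyl group passes through it as its lithium salt and is converted to the amide afterwards. Phenol 7 is a simple arene with a saturated chain.

**7 ⇒ 6 ⇒ 2 + 4.** The phenolic C–O bond is traced to the aryl bromide of 6, and the aryl–CH2 bond is cut to symmetrical dibromide 2 and ω-bromo acid 4. Because the two bromines of 2 are equivalent, mono-metalation poses no regiochemical question, and the second bromine later becomes the ether oxygen. The fifteen carbons of 4 provide the fourteen methylenes and, as the carboxyl carbon, the future chain-bearing carbon of ring A at the correct oxidation level, so no redox adjustment of the chain is needed. The forward coupling must tolerate a carboxylate.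

**2 ⇒ 1 and 4 ⇒ 3.** One O–CH3 bond leads to commercial 2,6-dibromo-4-methoxyphenol 1. Adding the elements of HBr across the ester C–O bond of 4 leads to commercial ω-pentadecalactone 3. Both are one-step operations.

## Roads not taken

**Alternative 1:** Ring B and the macrocycle are opened together in a Dötz benzannulation. Ring B is dissected into a carbene carbon with its two vinyl carbons, one CO and a terminal alkyne at the end of a fourteen-methylene tether on ring A, as in chromium carbene complex A2. Heating A2 in dilute solution would insert the alkyne and CO and close ring B and the 21-membered ring at once to give A1. A1 has the free central hydroxyl flanked by chain and aryloxy group and a methyl ether para to it.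
- Merits: the ring B oxygens arrive differentiated, macrocyclisation and arene construction are one operation, and macrocyclic variants of this benzannulation are known.
- Step economy: only demethylation follows, one step after the key step against three in the chosen plan. In this respect Alternative 1 is better.
- Weak points: A2 is a heat- and air-sensitive stoichiometric chromium reagent with a β-aryloxy substituent, a class prone to cyclopentannulation, furan formation and loss of the β-oxygen group.
- Weak points: with a long tether the orientation of alkyne insertion is no longer enforced, so isomeric cyclophanes and oligomers can form.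
- Weak points: ring A, with its meta pattern and a sixteen-carbon alkynyl chain, still has to be made separately.
- Comparison: the chosen plan offers metal-free key reagents, no separate synthesis of ring A, and a precursor (17) reached by ordinary polar chemistry.

**Alternative 2:** Ring B is opened at the single bond between the carbon of the remote hydroxyl and the adjacent CH, leading back to 4-alkenyl-4-hydroxycyclobutenone A4 from a squaric acid derivative. Thermolysis of A4 (Moore rearrangement) would give a dienylketene whose 6π closure and tautomerisation deliver free hydroquinone A3. The macrocycle would then be closed by hydroboration of the terminal alkene and intramolecular alkyl–aryl Suzuki coupling at the ring A bromide.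
- Merits: every ring B substituent is fixed by the order of additions to the four-membered ring, the rearrangement needs no reagent and is well precedented, and the hydroquinone oxidation level arrives directly. Resting wholly on known reaction types is an advantage over the chosen plan, whose key step has no direct precedent.
- Weak points: A4 has hydrogen at one ring carbon, so it needs a semisquarate-type precursor and a regiocontrolled organolithium addition.
- Weak points: A3 is air-sensitive and must be protected before palladium chemistry.
- Weak points: the macrocyclisation is a separate, entropically demanding sp3–sp2 coupling, and ring A is again imported as a prefunctionalised arene.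
- Comparison: the chosen plan is shorter, forms ring A, its substitution pattern and the ether link in one event, and closes the large ring by a simple acylation.

**Alternative 3:** The chain is cut between carbons 8 and 9 (counted from ring B), leading back to 21-membered allylic macrolactone A6 that already contains the diaryl ether. Its silyl ketene acetal would undergo Ireland–Claisen rearrangement to carbocyclic acid A5, transferring the ring from a lactone to a carbocycle of the same size.
- Merits: macrolactonisation is the most dependable large-ring closure, and the rearrangement is intramolecular and needs no dilution. On reliability of the ring closure this road is better.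
- Weak points: both arenes and the ether must first be joined by the hindered Ullmann coupling that the chosen plan avoids.
- Weak points: A5 carries a carboxyl group, a stereocentre and an E-alkene that the target lacks, so radical decarboxylation and hydrogenation are needed before demethylation.
- Weak points: the chair-like transition state must be reached across a 21-membered ring, with uncertain ketene acetal geometry.
- Comparison: the chosen plan also installs and removes two ester groups, so its advantage here is one of degree. What it adds is that ring A and the ether link are never separate synthetic problems.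

Key step: step 9

Remark on the chemistry: the addition of phenoxide to trichloroethylene is taken to give the E-1,2-dichlorovinyl ether, as is usual for this reaction. This geometry is destroyed in step 6 and the target has no stereocentre.

## Route

Step 1
Reactants: 1 2,6-dibromo-4-methoxyphenol
Product: 2 1,3-dibromo-2,5-dimethoxybenzene
Conditions: MeI, K2CO3, DMF, rt
Reagents that add atoms: iodomethane, CI
Why: Williamson O-methylation; the two ortho bromines make the phenol acidic enough for K2CO3, and the product has a mirror plane that makes both carbon–bromine bonds equivalent for step 3.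

Step 2
Reactants: 3 ω-pentadecalactone (oxacyclohexadecan-2-one)
Product: 4 15-bromopentadecanoic acid
Conditions: HBr (33% in AcOH), cat. H2SO4, 70 °C
Reagents that add atoms: hydrogen bromide, Br
Why: Acidolysis of the lactone with SN2 attack of bromide at the primary alkyl–oxygen carbon, the standard conversion of lactones into ω-bromoalkanoic acids; all fifteen carbons are kept, fourteen as the bridge and the carboxyl carbon as the future chain-bearing carbon of ring A.

Step 3
Reactants: 2 1,3-dibromo-2,5-dimethoxybenzene, 4 15-bromopentadecanoic acid
Product: 6 15-(3-bromo-2,5-dimethoxyphenyl)pentadecanoic acid, via (3-bromo-2,5-dimethoxyphenyl)magnesium chloride 5 (not isolated)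
Conditions: 2 (1.3 equiv), i-PrMgCl·LiCl, THF, −10 °C to rt; then 4 pretreated with i-PrMgCl (1.0 equiv), Li2CuCl4 (5 mol%), NMP, THF, 0 °C to rt; aq. HCl
Reagents that add atoms: none
Why: Bromine–magnesium exchange on symmetrical 2 stops after one bromine because the aryl Grignard is deactivated towards a second exchange, so 5 forms without a regiochemical question; copper-catalysed Grignard–alkyl bromide cross-coupling (Kochi type, accelerated by NMP) is fast at a primary bromide and is established for ω-bromoalkanoic acids used as halomagnesium carboxylates; acid–base extraction separates 6 from neutral arenes.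

Step 4
Reactants: 6 15-(3-bromo-2,5-dimethoxyphenyl)pentadecanoic acid
Product: 7 15-(3-hydroxy-2,5-dimethoxyphenyl)pentadecanoic acid
Conditions: Pd2(dba)3 (2 mol%), t-BuXPhos (8 mol%), KOH (5 equiv), 1,4-dioxane/H2O, 100 °C; aq. HCl
Reagents that add atoms: potassium hydroxide, [K+].[OH-]
Why: Palladium-catalysed hydroxylation of an aryl bromide with hydroxide; the bulky biarylphosphine favours reductive elimination to the phenoxide over diaryl ether formation, an ortho methoxy group is tolerated, and the carboxylate is inert in aqueous base.

Step 5
Reactants: 7 15-(3-hydroxy-2,5-dimethoxyphenyl)pentadecanoic acid, 8 trichloroethylene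
Product: 9 15-{3-[(E)-1,2-dichloroethenyloxy]-2,5-dimethoxyphenyl}pentadecanoic acid
Conditions: K2CO3 (3 equiv), DMF, 70 °C; aq. NaHCO3, then acidification to pH 4
Reagents that add atoms: none
Why: Base-mediated addition of a phenoxide to trichloroethylene (elimination to dichloroacetylene, then anti addition of ArO–H), the standard preparation of aryl E-1,2-dichlorovinyl ethers; the phenoxide is far more nucleophilic than the carboxylate, and any dichlorovinyl ester formed at the carboxyl group is an activated enol ester that the bicarbonate work-up hydrolyses back to the acid.

Step 6
Reactants: 9 15-{3-[(E)-1,2-dichloroethenyloxy]-2,5-dimethoxyphenyl}pentadecanoic acid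
Product: 12 15-[3-(ethynyloxy)-2,5-dimethoxyphenyl]pentadecanoic acid, via lithium chloroethynyl ether carboxylate 10 (not isolated), via dilithio acetylide carboxylate 11 (not isolated)
Conditions: n-BuLi (3.2 equiv), THF, −78 °C; aq. NaH2PO4 (pH 4)
Reagents that add atoms: none
Why: The first equivalent of n-BuLi forms the lithium carboxylate; the next two effect the known conversion of aryl dichlorovinyl ethers into lithium aryloxyacetylides (vinyl deprotonation and loss of LiCl to 10, then chlorine–lithium exchange to 11), and protonation gives the terminal ynol ether; at −78 °C an alkyllithium attacks a lithium carboxylate only slowly, and the weakly acidic phosphate quench avoids hydration of the ynol ether, which is used at once.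

Step 7
Reactants: 12 15-[3-(ethynyloxy)-2,5-dimethoxyphenyl]pentadecanoic acid
Product: 14 15-[3-(ethynyloxy)-2,5-dimethoxyphenyl]-N-methoxy-N-methylpentadecanamide, via acyl imidazole 13 (not isolated)
Conditions: CDI, CH2Cl2, 0 °C to rt; then MeNH(OMe)·HCl, rt
Reagents that add atoms: N,O-dimethylhydroxylamine hydrochloride, CNOC.Cl
Why: Amide formation through the acyl imidazole runs under neutral to weakly basic conditions, with no strong acid, Lewis acid or electrophile that an aryl ynol ether would not survive; the N-methoxy-N-methyl amide is chosen because its adduct with an acetylide does not collapse before work-up.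

Step 8
Reactants: 14 15-[3-(ethynyloxy)-2,5-dimethoxyphenyl]-N-methoxy-N-methylpentadecanamide
Product: 17 21-membered macrocyclic aryloxy ynone (2,5-dimethoxybenzene bridged from C1 to C3 by O–C≡C–C(=O)–(CH2)14), via lithium acetylide 15 (not isolated), via chelated tetrahedral adduct 16 (not isolated)
Conditions: LiN(SiMe3)2 (1.5 equiv), THF (0.001 M), −78 to 0 °C; inverse quench into cold 0.5 M HCl
Reagents that add atoms: none
Why: The hindered amide base deprotonates the ynol ether C–H to give 15, which adds to the remote amide carbonyl (addition of a lithium alkoxyacetylide to an N-methoxy-N-methyl amide, the usual route to alkoxyethynyl ketones, here intramolecular) to give 16; 16 releases the ynone only on quench, so the base never meets Michael acceptor 17, and cold acid protonates the liberated N,O-dimethylhydroxylamine before it can add to the ynone. True high dilution is needed because the acetylide is long-lived.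

Step 9
Reactants: 17 21-membered macrocyclic aryloxy ynone, 18 dimethyl 1,3-acetonedicarboxylate
Product: 21 macrocyclic dimethyl 2-hydroxyisophthalate (ring A: 2-hydroxy-1,3-bis(methoxycarbonyl)benzene with the (CH2)14 bridge at C4 and the ether oxygen to ring B at C6), via Michael adduct 19 (not isolated), via aldol carbinol 20 (not isolated)
Conditions: 18 (1.05 equiv), NaH (1.05 equiv), THF, 0 °C; add 17, 0 °C to rt; then 1 M HCl, rt
Reagents that add atoms: none
Why: Proposed new method: the sodium enolate of 18 should add in conjugate fashion to the alkyne carbon of 17 that bears the aryloxy group, giving β-aryloxy enone 19 after proton transfer; the second activated methylene then attacks the ketone in a 6-exo-trig aldol closure of ring A to carbinol 20, and loss of water with enolisation of the ring ketone gives aromatic 21. The closest known reaction type is the one-pot Michael–aldol benzannulation of dimethyl acetonedicarboxylate with alkynals and carbon-substituted alkynones, which gives 2-hydroxyisophthalates under these conditions; an oxygen-substituted alkyne terminus and a macrocyclic ynone have not been used. Regiochemistry rests on conjugation: the ketone makes the oxygen-bearing carbon the β-position, the site at which amines and alcohols add to alkoxyethynyl ketones. Retention of the ether rests on oxidation level: because the electrophile is an alkyne, aromatisation is reached by losing water, whereas expulsion of the ring B phenoxide from 19 would have to produce a cumulene. Under the basic conditions 19 exists as its delocalised enolate, which is not electrophilic, so a second nucleophile cannot displace the aryloxy group, and 18 is limited to 1.05 equivalents. The E and Z forms of 19 interconvert through that enolate, so the geometry needed for cyclisation is available, and the acid work-up completes dehydration of 20. No stereocentre survives, since the sp3 centres of 20 become sp2 on aromatisation.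

Step 10
Reactants: 21 macrocyclic dimethyl 2-hydroxyisophthalate
Product: 22 macrocyclic 2-hydroxyisophthalic acid (diacid of 21)
Conditions: KOH, DMSO/H2O, 100 °C; aq. HCl
Reagents that add atoms: potassium hydroxide, [K+].[OH-]
Why: Saponification; hot hydroxide in aqueous DMSO is used because each ester is flanked on both sides and sits next to a phenoxide, while the diaryl ether and the methyl ethers are inert to it.

Step 11
Reactants: 22 macrocyclic 2-hydroxyisophthalic acid
Product: 23 ring B dimethyl ether of the target (macrocyclic 3-aryloxy-5-alkylphenol)
Conditions: Cu2O (10 mol%), 1,10-phenanthroline (20 mol%), NMP/quinoline, 170 °C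
Reagents that add atoms: none
Why: Copper-catalysed protodecarboxylation of an electron-rich salicylic-type diacid; each carboxyl is ortho to the hydroxyl and ortho or para to the aryloxy oxygen, so ipso protonation is easy, as in the decarboxylation of resorcylic and orsellinic acids.

Step 12
Reactants: 23 ring B dimethyl ether of the target
Product: 24 target macrocycle CNP0393720.0
Conditions: BBr3, CH2Cl2, −78 °C to rt; MeOH, then aq. Na2S2O4
Reagents that add atoms: none
Why: Lewis-acid cleavage of aryl methyl ethers by BBr3, to which diaryl ethers are inert; the hydroquinone is set free only in this last step and the reductive work-up keeps it from oxidising to the quinone.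

## Compound list

1 | 2,6-dibromo-4-methoxyphenol | COc1cc(Br)c(O)c(Br)c1 | starting material
2 | 1,3-dibromo-2,5-dimethoxybenzene | COc1cc(Br)c(OC)c(Br)c1 | intermediate
3 | ω-pentadecalactone (oxacyclohexadecan-2-one) | O=C1CCCCCCCCCCCCCCO1 | starting material
4 | 15-bromopentadecanoic acid | OC(=O)CCCCCCCCCCCCCCBr | intermediate
5 | (3-bromo-2,5-dimethoxyphenyl)magnesium chloride (not isolated) | COc1cc(Br)c(OC)c([Mg]Cl)c1 | intermediate
6 | 15-(3-bromo-2,5-dimethoxyphenyl)pentadecanoic acid | COc1cc(Br)c(OC)c(CCCCCCCCCCCCCCC(=O)O)c1 | intermediate
7 | 15-(3-hydroxy-2,5-dimethoxyphenyl)pentadecanoic acid | COc1cc(O)c(OC)c(CCCCCCCCCCCCCCC(=O)O)c1 | intermediate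
8 | trichloroethylene | ClC=C(Cl)Cl | starting material
9 | 15-{3-[(E)-1,2-dichloroethenyloxy]-2,5-dimethoxyphenyl}pentadecanoic acid | COc1cc(O/C(Cl)=C\Cl)c(OC)c(CCCCCCCCCCCCCCC(=O)O)c1 | intermediate
10 | lithium 15-[3-(chloroethynyloxy)-2,5-dimethoxyphenyl]pentadecanoate (not isolated) | COc1cc(OC#CCl)c(OC)c(CCCCCCCCCCCCCCC(=O)O[Li])c1 | intermediate
11 | lithium 15-{2,5-dimethoxy-3-[(lithioethynyl)oxy]phenyl}pentadecanoate (not isolated) | COc1cc(OC#C[Li])c(OC)c(CCCCCCCCCCCCCCC(=O)O[Li])c1 | intermediate
12 | 15-[3-(ethynyloxy)-2,5-dimethoxyphenyl]pentadecanoic acid | COc1cc(OC#C)c(OC)c(CCCCCCCCCCCCCCC(=O)O)c1 | intermediate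
13 | 15-[3-(ethynyloxy)-2,5-dimethoxyphenyl]-1-(imidazol-1-yl)pentadecan-1-one (not isolated) | COc1cc(OC#C)c(OC)c(CCCCCCCCCCCCCCC(=O)n2ccnc2)c1 | intermediate
14 | 15-[3-(ethynyloxy)-2,5-dimethoxyphenyl]-N-methoxy-N-methylpentadecanamide | COc1cc(OC#C)c(OC)c(CCCCCCCCCCCCCCC(=O)N(C)OC)c1 | intermediate
15 | lithium acetylide of 14 (not isolated) | COc1cc(OC#C[Li])c(OC)c(CCCCCCCCCCCCCCC(=O)N(C)OC)c1 | intermediate
16 | lithium alkoxide of the macrocyclic N-methoxy-N-methyl hemiaminal (tetrahedral adduct, racemic, not isolated) | COc1cc2c(OC)c(c1)OC#CC(O[Li])(N(C)OC)CCCCCCCCCCCCCC2 | intermediate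
17 | 21-membered macrocyclic aryloxy ynone (2,5-dimethoxybenzene bridged from C1 to C3 by O–C≡C–C(=O)–(CH2)14) | COc1cc2c(OC)c(c1)OC#CC(=O)CCCCCCCCCCCCCC2 | intermediate
18 | dimethyl 1,3-acetonedicarboxylate (dimethyl 3-oxopentanedioate) | COC(=O)CC(=O)CC(=O)OC | starting material
19 | Michael adduct: macrocyclic β-aryloxy enone with the CH(CO2Me)C(=O)CH2CO2Me residue on the aryloxy-bearing alkene carbon (double-bond isomers interconvert, not isolated) | COc1cc2c(OC)c(c1)OC(C(C(=O)OC)C(=O)CC(=O)OC)=CC(=O)CCCCCCCCCCCCCC2 | intermediate
20 | aldol carbinol: macrocycle-fused dimethyl 4-aryloxy-6-hydroxy-2-oxocyclohex-4-ene-1,3-dicarboxylate (diastereomer mixture, not isolated) | COc1cc2c(OC)c(c1)OC1=CC(O)(CCCCCCCCCCCCCC2)C(C(=O)OC)C(=O)C1C(=O)OC | intermediate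
21 | macrocyclic dimethyl 2-hydroxyisophthalate (target skeleton, ring B dimethyl ether, two esters flanking the ring A hydroxyl) | COC(=O)c1c(O)c(C(=O)OC)c2cc1Oc1cc(OC)cc(c1OC)CCCCCCCCCCCCCC2 | intermediate
22 | macrocyclic 2-hydroxyisophthalic acid (diacid of 21) | OC(=O)c1c(O)c(C(=O)O)c2cc1Oc1cc(OC)cc(c1OC)CCCCCCCCCCCCCC2 | intermediate
23 | ring B dimethyl ether of the target | Oc1cc2cc(c1)Oc1cc(OC)cc(c1OC)CCCCCCCCCCCCCC2 | intermediate
24 | target macrocycle CNP0393720.0 | Oc1cc2cc(c1)Oc1cc(O)cc(c1O)CCCCCCCCCCCCCC2 | target

## Step count and risks

Total: 12 steps. Longest linear sequence: 11 steps (steps 1 and 3 to 12, from 1). Step 2 is a one-step side branch.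

**Step 9 (key step, proposed new method).** The most likely failure is loss of the ether link. After the conjugate addition, the ring B phenoxide may be expelled or displaced by a second nucleophile, which opens the macrocycle. This becomes likely if the aldol closure is slow, because the ketone of 19 is part of a vinylogous ester and therefore a weak electrophile.

The fallback uses only known reactions. It sets out from 6 and comes back at 23.
- Acid 6 is converted with CDI and MeNH(OMe)·HCl into 15-(3-bromo-2,5-dimethoxyphenyl)-N-methoxy-N-methylpentadecanamide F1.
- Ethynylmagnesium bromide turns F1 into the terminal ynone 17-(3-bromo-2,5-dimethoxyphenyl)heptadec-1-yn-3-one F2.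
- F2 undergoes the documented Michael–aldol benzannulation with 18 (NaH, THF) to dimethyl 4-[14-(3-bromo-2,5-dimethoxyphenyl)tetradecyl]-2-hydroxybenzene-1,3-dicarboxylate F3.
- Saponification gives 4-[14-(3-bromo-2,5-dimethoxyphenyl)tetradecyl]-2-hydroxybenzene-1,3-dicarboxylic acid F4, and copper-catalysed protodecarboxylation gives 3-[14-(3-bromo-2,5-dimethoxyphenyl)tetradecyl]phenol F5.
- Iridium-catalysed C–H borylation ([Ir(OMe)(cod)]2, 4,4'-di-tert-butyl-2,2'-bipyridine, HBpin) goes to the only ring position without an ortho substituent and gives 3-[14-(3-bromo-2,5-dimethoxyphenyl)tetradecyl]-5-(4,4,5,5-tetramethyl-1,3,2-dioxaborolan-2-yl)phenol F6.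
- Oxidation with H2O2 and NaOH gives 5-[14-(3-bromo-2,5-dimethoxyphenyl)tetradecyl]benzene-1,3-diol F7.
- The two hydroxyls of F7 are equivalent, so intramolecular Ullmann etherification at the ring B bromide (CuI, picolinic acid, K3PO4, DMSO, high dilution) gives 23.

**Step 8.** The most likely failure is intermolecular acylation to dimers and oligomers. Attack of the acetylide on an amide twenty atoms away is slow, so the acetylide accumulates. Slow base-induced decomposition of the N-methoxy amide and conjugate addition of the liberated amine during quench are further losses.

The fallback sets out from 14 and comes back at 17. It replaces anionic acylation by a chromium-mediated aldehyde alkynylation.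
- Iodination of the alkyne C–H (NIS, cat. DBU, MeCN) gives 15-[3-(iodoethynyloxy)-2,5-dimethoxyphenyl]-N-methoxy-N-methylpentadecanamide F8.
- i-Bu2AlH at −78 °C reduces the amide to 15-[3-(iodoethynyloxy)-2,5-dimethoxyphenyl]pentadecanal F9.
- Nozaki–Hiyama–Kishi macrocyclisation (CrCl2, cat. NiCl2, THF/DMF, high dilution) gives the macrocyclic aryloxy propargylic alcohol F10.
- Oxidation with MnO2 gives 17.

**Step 6.** The most likely failure is addition of butyllithium to the carboxylate, giving a butyl ketone, or incomplete chlorine–lithium exchange. Three equivalents of a strong nucleophile meet a carboxylate salt of limited solubility. Slow addition of the free acid to the ynol ether during isolation is a second risk.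

The fallback sets out from 9 and comes back at 14.
- Acid 9 is coupled with O-methylhydroxylamine hydrochloride (CDI) to 15-{3-[(E)-1,2-dichloroethenyloxy]-2,5-dimethoxyphenyl}-N-methoxypentadecanamide F11.
- The N–H of F11 is deprotonated first, and the amidate shields the carbonyl during the elimination with n-BuLi (3.3 equiv, −78 °C), which gives 15-[3-(ethynyloxy)-2,5-dimethoxyphenyl]-N-methoxypentadecanamide F12.
- N-Methylation (MeI, K2CO3, DMF), which does not touch the alkyne C–H, gives 14.

**Step 3.** The most likely failure is diversion of the aryl Grignard into homocoupling, reduction, or coupling with the isopropyl bromide released by the exchange. Aryl Grignards couple less readily than alkyl Grignards under copper catalysis, and the magnesium carboxylate may be poorly soluble.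

The fallback sets out from 4 (with 2) and comes back at 7.
- Fischer esterification of 4 gives methyl 15-bromopentadecanoate F13.
- Zinc insertion (Zn, cat. I2, DMA, 80 °C) gives (15-methoxy-15-oxopentadecyl)zinc bromide F14.
- Negishi coupling with an excess of 2 (Pd(OAc)2, SPhos, THF) gives methyl 15-(3-bromo-2,5-dimethoxyphenyl)pentadecanoate F15.
- Under the conditions of step 4, KOH replaces the bromide and saponifies the ester, giving 7.

## Further compounds

F1 | step 9 | 15-(3-bromo-2,5-dimethoxyphenyl)-N-methoxy-N-methylpentadecanamide | COc1cc(Br)c(OC)c(CCCCCCCCCCCCCCC(=O)N(C)OC)c1
F2 | step 9 | 17-(3-bromo-2,5-dimethoxyphenyl)heptadec-1-yn-3-one | C#CC(=O)CCCCCCCCCCCCCCc1cc(OC)cc(Br)c1OC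
F3 | step 9 | dimethyl 4-[14-(3-bromo-2,5-dimethoxyphenyl)tetradecyl]-2-hydroxybenzene-1,3-dicarboxylate | COC(=O)c1ccc(CCCCCCCCCCCCCCc2cc(OC)cc(Br)c2OC)c(C(=O)OC)c1O
F4 | step 9 | 4-[14-(3-bromo-2,5-dimethoxyphenyl)tetradecyl]-2-hydroxybenzene-1,3-dicarboxylic acid | OC(=O)c1ccc(CCCCCCCCCCCCCCc2cc(OC)cc(Br)c2OC)c(C(=O)O)c1O
F5 | step 9 | 3-[14-(3-bromo-2,5-dimethoxyphenyl)tetradecyl]phenol | Oc1cccc(CCCCCCCCCCCCCCc2cc(OC)cc(Br)c2OC)c1
F6 | step 9 | 3-[14-(3-bromo-2,5-dimethoxyphenyl)tetradecyl]-5-(4,4,5,5-tetramethyl-1,3,2-dioxaborolan-2-yl)phenol | Oc1cc(CCCCCCCCCCCCCCc2cc(OC)cc(Br)c2OC)cc(B2OC(C)(C)C(C)(C)O2)c1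
F7 | step 9 | 5-[14-(3-bromo-2,5-dimethoxyphenyl)tetradecyl]benzene-1,3-diol | Oc1cc(O)cc(CCCCCCCCCCCCCCc2cc(OC)cc(Br)c2OC)c1
F8 | step 8 | 15-[3-(iodoethynyloxy)-2,5-dimethoxyphenyl]-N-methoxy-N-methylpentadecanamide | COc1cc(OC#CI)c(OC)c(CCCCCCCCCCCCCCC(=O)N(C)OC)c1
F9 | step 8 | 15-[3-(iodoethynyloxy)-2,5-dimethoxyphenyl]pentadecanal | COc1cc(OC#CI)c(OC)c(CCCCCCCCCCCCCCC=O)c1
F10 | step 8 | macrocyclic aryloxy propargylic alcohol (carbinol corresponding to 17, racemic) | COc1cc2c(OC)c(c1)OC#CC(O)CCCCCCCCCCCCCC2
F11 | step 6 | 15-{3-[(E)-1,2-dichloroethenyloxy]-2,5-dimethoxyphenyl}-N-methoxypentadecanamide | COc1cc(O/C(Cl)=C\Cl)c(OC)c(CCCCCCCCCCCCCCC(=O)NOC)c1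
F12 | step 6 | 15-[3-(ethynyloxy)-2,5-dimethoxyphenyl]-N-methoxypentadecanamide | COc1cc(OC#C)c(OC)c(CCCCCCCCCCCCCCC(=O)NOC)c1
F13 | step 3 | methyl 15-bromopentadecanoate | COC(=O)CCCCCCCCCCCCCCBr
F14 | step 3 | (15-methoxy-15-oxopentadecyl)zinc bromide | COC(=O)CCCCCCCCCCCCCC[Zn]Br
F15 | step 3 | methyl 15-(3-bromo-2,5-dimethoxyphenyl)pentadecanoate | COc1cc(Br)c(OC)c(CCCCCCCCCCCCCCC(=O)OC)c1
A1 | alternative 1 | macrocyclic 4-methoxyphenol (ring A methyl ether, remote ring B methyl ether, central ring B hydroxyl free) | COc1cc2cc(c1)Oc1cc(OC)cc(c1O)CCCCCCCCCCCCCC2
A2 | alternative 1 | pentacarbonyl{(E)-3-[3-(hexadec-15-ynyl)-5-methoxyphenoxy]-1-methoxyprop-2-enylidene}chromium | COC(/C=C/Oc1cc(OC)cc(CCCCCCCCCCCCCCC#C)c1)=[Cr](=C=O)(=C=O)(=C=O)(=C=O)=C=O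
A3 | alternative 2 | 2-(3-bromo-5-methoxyphenoxy)-6-(tetradec-13-enyl)benzene-1,4-diol | COc1cc(Br)cc(c1)Oc1cc(O)cc(CCCCCCCCCCCCC=C)c1O
A4 | alternative 2 | 3-(3-bromo-5-methoxyphenoxy)-4-(hexadeca-1,15-dien-2-yl)-4-hydroxycyclobut-2-en-1-one (racemic) | O=C1C=C(Oc2cc(Br)cc(OC)c2)C1(O)C(=C)CCCCCCCCCCCCC=C
A5 | alternative 3 | 21-membered carbocyclic (E)-alkenyl carboxylic acid (racemic, one enantiomer drawn) | COc1cc2cc(c1)Oc1cc(OC)cc(c1OC)CCCCC/C=C/C[C@H](C(=O)O)CCCCC2
A6 | alternative 3 | 21-membered allylic macrolactone with a vinyl group on the carbinol carbon (racemic) | COc1cc2cc(c1)Oc1cc(OC)cc(c1OC)CCCCCC(C=C)OC(=O)CCCCCC2
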